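(All runs were generated by integration from invented constants; noise was put on by code.)

Late in both earlier runs the readings of Z stayed level within their scatter, well short of the whole charge of E, and I wanted to know what that level was worth for a new flask.

| flask | E | D | remark | time |
|---|---|---|---|---|
| larch | 0.30 M (in portions, 4) | 0.084 M | run made earlier; portions every 40 s |  |
| ash | 0.30 M (in portions, 4) | 0.13 M | run made earlier; portions every 40 s |  |
| flask | 0.30 M (in portions, 4) | 0.0600 M | the portions of E follow each other after 40 s, the first at the start | 2.5 h |

- larch (time / h: Z / %): 0.417: 33.0; 0.833: 39.3; 1.33: 43.2; 1.50: 41.5; 2.00: 42.0; 2.50: 42.8; 3.00: 43.6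
- ash (time / h: Z / %): 0.167: 17.8; 0.500: 28.5; 0.833: 30.5; 1.33: 30.5; 2.00: 33.2; 2.50: 31.3; 3.00: 32.0

(standard deviation of a reading: 1 percentage point)

- why nothing more happens at 2.5 h, or that something still does (it is still moving / forward and back rates have come level / all of E has reacted)
- amount of Z at 2.5 h, in percent of the E charged

- percent here means E units held: one Z counts as two
- the reaction counts as stopped when no species that holds the E changes by six tenths of a point or more over the second half of the time

Would this flask stand still at the asked time? The ash run read 30.5 % at 0.833 h with no clear rise after, and 2.5 h is 3.00 times as long, so I took the new flask as stopped by then.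

Stopped how? Over their last five readings the larch run averaged 42.6 % and the ash run, with more D, 31.5 %. In the larch run, even if D took up one E each, 29.4 % of the E stayed unaccounted for, so I assumed free E standing in balance with Z.

Does one number serve both runs? Z over free E squared, the equilibrium constant, read 8.23 /M in the larch run and 8.29 /M in the ash run, each reading good to 1 percentage point. Their mean, 8.26 /M, is my balance constant. For the new flask I counted 0.240 M of E left once D had taken up one E each, and my constant then gave free E 0.0940 M and Z 48.7 %.

The forecast, with a constant of 8.5 to 8.8 per molar against my 8.26 /M, said forward and back rates have come level and 49 %, holding that “the flat level is set by D and not by time”.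

The flask gave: forward and back rates have come level, with Z at 49.3 %.

    2 E ⇌ Z (K = 8.70 /M, k = 0.00188 /M/s)
    E + D → X (k = 0.0274 /M/s)

Z in the flask stood at 48.8 % at 1.25 h and at 49.3 % at 25.0 h, and the balance of E and Z, by that step alone and both ways together, relaxed at 2.50 h with a half-life of 0.212 h, shorter than 2.5 h. In the flask, with E and the time held, moving the answer by 5 points took D down to 0.0405 M or up to 0.0798 M. For the neighbour charged with 1.2 M of E, my balance constant gave free E 0.234 M and Z 75.5 %; that neighbour gave Z 75.9 %.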